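The target's two ketones, C3 and C7, are 1,5-related, so a temporary C3–C7 bond folds C3–C7 into a five-membered ring that maps onto the cyclopentane of the dextrorotatory bicyclic lactone diol 12 (C5–O and C6–CH2O trans, C7 carrying C8). The route rests on deleting that bond: Baeyer–Villiger oxidation of the C3 cyclopentanone inserts oxygen between C3 and C7 with retention, giving in one operation a six-membered lactone with C3 at acid level and C7 as a masked carbinol. The precursor is an all-trans 2,3,4-trisubstituted cyclopentanone bearing the C8 stereocentre with differentiated C9/C17 oxymethyl arms. The C10–C15 alkenyl iodide is attached at C9 afterwards.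

Key step: step 14

Remark 1: locants follow the open chain of the target (C1–C15 from the ethyl-ketone methyl to the alkene methyl; C16 and C17 are the hydroxymethyl carbons on C6 and C8); TBS = tert-butyldimethylsilyl, TBSO = its oxy form, TES = triethylsilyl, Bn = benzyl.
Remark 2: the target is addressed as the open-chain diketone drawn; hemiketal tautomers of the final polyol are not considered.
Remark 3: C8 is set by convex-face alkylation of the lactone enolate; the new CH2O arm becomes C9 and the lactone carbonyl carbon becomes C17, which gives the C8 configuration of the target and the precursor skeleton in five steps.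
Remark 4: in the target C9–OH and the C10–C11 epoxide are threo-related, whereas hydroxyl-directed epoxidation of a 2-methyl allylic alcohol is erythro-selective; the epoxide is therefore built on the 9R epimer and C9 is inverted afterwards (steps 17–20).

Step 1
Reactants: 1 methyl (R)-3-hydroxy-2-methylpropanoate
Product: 2 methyl (R)-3-(tert-butyldimethylsilyloxy)-2-methylpropanoate
Conditions: TBSCl, imidazole, CH2Cl2, 0 °C to rt
Reagents that add atoms: tert-butyldimethylsilyl chloride, CC(C)(C)[Si](C)(C)Cl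
Why: Imidazole-promoted O-silylation of the primary alcohol is routine and leaves the stereocentre untouched.

Step 2
Reactants: 2 methyl (R)-3-(tert-butyldimethylsilyloxy)-2-methylpropanoate
Product: 3 (R)-3-(tert-butyldimethylsilyloxy)-2-methylpropanal
Conditions: i-Bu2AlH (1.05 equiv), CH2Cl2, −78 °C; aq potassium sodium tartrate
Reagents that add atoms: none
Why: Partial ester reduction with i-Bu2AlH stops at the aluminium hemiacetal at −78 °C and releases the aldehyde on work-up, and the α-stereocentre is kept by cold neutral handling and immediate use.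

Step 3
Reactants: 3 (R)-3-(tert-butyldimethylsilyloxy)-2-methylpropanal
Product: 4 tert-butyldimethylsilyl ether of (2S,3Z)-2-methylpent-3-en-1-ol
Conditions: EtPPh3Br, NaN(SiMe3)2, THF, −78 °C to rt
Reagents that add atoms: ethyltriphenylphosphonium bromide, CC[P+](c1ccccc1)(c1ccccc1)c1ccccc1.[Br-]
Why: Wittig olefination with a non-stabilised, lithium-free ylide is kinetically Z-selective (this sets the C13=C14 geometry) and does not epimerise the α-branched aldehyde at low temperature.

Step 4
Reactants: 4 tert-butyldimethylsilyl ether of (2S,3Z)-2-methylpent-3-en-1-ol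
Product: 5 (2S,3Z)-2-methylpent-3-en-1-ol
Conditions: Bu4NF, THF, 0 °C to rt
Reagents that add atoms: none
Why: Fluoride-induced desilylation frees the primary alcohol, which is volatile and is carried on in solution.

Step 5
Reactants: 5 (2S,3Z)-2-methylpent-3-en-1-ol
Product: 6 (2S,3Z)-2-methylpent-3-enal
Conditions: Dess–Martin periodinane, NaHCO3, CH2Cl2, 0 °C
Reagents that add atoms: none
Why: Dess–Martin oxidation under buffered, base-free conditions should give the β,γ-unsaturated aldehyde without conjugation or epimerisation, provided it is used at once.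

Step 6
Reactants: 6 (2S,3Z)-2-methylpent-3-enal
Product: 7 (3S,4Z)-1,1-dibromo-3-methylhexa-1,4-diene
Conditions: CBr4, PPh3, Zn, CH2Cl2, rt; then 6, 0 °C
Reagents that add atoms: carbon tetrabromide, BrC(Br)(Br)Br
Why: First stage of the Corey–Fuchs reaction, a Wittig-type dibromo-olefination with Ph3P=CBr2 preformed with zinc so that neither excess phosphine nor acid meets the sensitive aldehyde.

Step 7
Reactants: 7 (3S,4Z)-1,1-dibromo-3-methylhexa-1,4-diene
Product: 9 (4S,5Z)-4-methylhept-5-en-2-yne, via lithium acetylide 8 (not isolated)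
Conditions: n-BuLi (2.1 equiv), THF, −78 °C; then MeI, −78 °C to rt
Reagents that add atoms: iodomethane, CI
Why: Second stage of the Corey–Fuchs reaction, in which bromine–lithium exchange and 1,2-shift give the lithium acetylide that is C-methylated in the same flask.

Step 8
Reactants: 9 (4S,5Z)-4-methylhept-5-en-2-yne
Product: 11 (2E,4S,5Z)-2-iodo-4-methylhepta-2,5-diene, via alkenylzirconocene chloride 10 (not isolated)
Conditions: Cp2Zr(H)Cl (1.5 equiv), THF, rt; then I2, 0 °C
Reagents that add atoms: iodine, II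
Why: Hydrozirconation adds H–Zr syn across the alkyne with zirconium at the less hindered methyl-bearing carbon (equilibrated by the slight excess of reagent), and iodinolysis with retention gives the E-iodide, while the internal Z-alkene reacts far more slowly.

Step 9
Reactants: 12 (3aS,4R,5S,6aR)-5-hydroxy-4-(hydroxymethyl)hexahydro-2H-cyclopenta[b]furan-2-one
Product: 13 (3aS,4R,5S,6aR)-5-(TBSO)-4-(TBSO-methyl)hexahydro-2H-cyclopenta[b]furan-2-one
Conditions: TBSCl (2.5 equiv), imidazole, DMF, rt
Reagents that add atoms: tert-butyldimethylsilyl chloride, CC(C)(C)[Si](C)(C)Cl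
Why: Exhaustive O-silylation protects both hydroxyls (the future C5–OH and C16–OH) as ethers that survive every later step and fall together at the end.

Step 10
Reactants: 13 (3aS,4R,5S,6aR)-5-(TBSO)-4-(TBSO-methyl)hexahydro-2H-cyclopenta[b]furan-2-one
Product: 15 (3S,3aR,4R,5S,6aR)-3-[(benzyloxy)methyl]-5-(TBSO)-4-(TBSO-methyl)hexahydro-2H-cyclopenta[b]furan-2-one (new arm on the convex face; the 3a descriptor changes by priority only), via lithium enolate 14 (not isolated)
Conditions: LiN(i-Pr)2, THF, −78 °C; then BnOCH2Cl, −78 to −40 °C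
Reagents that add atoms: benzyl chloromethyl ether, ClCOCc1ccccc1
Why: Alkylation of a lactone lithium enolate with a reactive α-chloro ether, in which the electrophile enters on the convex face of the cis-fused bicycle (cis to H-3a, away from the cyclopentane ring and its C5 silyloxy group) and so fixes C8.

Step 11
Reactants: 15 (3S,3aR,4R,5S,6aR)-3-[(benzyloxy)methyl]-5-(TBSO)-4-(TBSO-methyl)hexahydro-2H-cyclopenta[b]furan-2-one
Product: 16 (1R,2S,3R,4S)-2-[(2R)-1-(benzyloxy)-3-hydroxypropan-2-yl]-4-(TBSO)-3-(TBSO-methyl)cyclopentan-1-ol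
Conditions: LiBH4, THF, 0 °C to rt
Reagents that add atoms: none
Why: Hydride reduction of the lactone to the diol with LiBH4, which leaves silyl and benzyl ethers and all stereocentres intact.

Step 12
Reactants: 16 (1R,2S,3R,4S)-2-[(2R)-1-(benzyloxy)-3-hydroxypropan-2-yl]-4-(TBSO)-3-(TBSO-methyl)cyclopentan-1-ol
Product: 17 (1R,2S,3R,4S)-2-[(2S)-1-(benzyloxy)-3-(TBSO)propan-2-yl]-4-(TBSO)-3-(TBSO-methyl)cyclopentan-1-ol
Conditions: TBSCl (1.05 equiv), imidazole, CH2Cl2, −10 °C
Reagents that add atoms: tert-butyldimethylsilyl chloride, CC(C)(C)[Si](C)(C)Cl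
Why: Sterically controlled mono-silylation, since the primary C17 hydroxyl reacts far faster than the hindered ring carbinol.

Step 13
Reactants: 17 (1R,2S,3R,4S)-2-[(2S)-1-(benzyloxy)-3-(TBSO)propan-2-yl]-4-(TBSO)-3-(TBSO-methyl)cyclopentan-1-ol
Product: 18 (2S,3R,4S)-2-[(2S)-1-(benzyloxy)-3-(TBSO)propan-2-yl]-4-(TBSO)-3-(TBSO-methyl)cyclopentan-1-one (C3–C9 cyclopentanone)
Conditions: Dess–Martin periodinane, NaHCO3, CH2Cl2, 0 °C to rt
Reagents that add atoms: none
Why: Dess–Martin oxidation of the only free hydroxyl under buffered conditions avoids β-elimination of the C5 silyloxy group, and C7 already has the thermodynamically preferred trans relation to C6.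

Step 14
Reactants: 18 (2S,3R,4S)-2-[(2S)-1-(benzyloxy)-3-(TBSO)propan-2-yl]-4-(TBSO)-3-(TBSO-methyl)cyclopentan-1-one
Product: 20 (4S,5S,6S)-6-[(2S)-1-(benzyloxy)-3-(TBSO)propan-2-yl]-4-(TBSO)-5-(TBSO-methyl)tetrahydro-2H-pyran-2-one (C3–C9 δ-lactone), via peroxyester adduct 19 (not isolated)
Conditions: m-CPBA, NaHCO3, CH2Cl2, 0 °C to rt
Reagents that add atoms: 3-chloroperoxybenzoic acid, OOC(=O)c1cccc(Cl)c1
Why: Baeyer–Villiger oxidation: the peracid adds to the C3 carbonyl to give the tetrahedral peroxyester adduct 19, whose C7–C3 bond, antiperiplanar to the breaking O–O bond, migrates to oxygen in a concerted 1,2-shift as 3-chlorobenzoate leaves. The closest known reaction type is the peracid ring expansion of 2-alkylcyclopentanones to 6-alkyl δ-lactones. The six-membered lactone is formed not by a cyclisation but by ring expansion of the five-membered ring, oxygen being inserted into the C3–C7 bond. No stereocentre is created, and C7 migrates with retention because the shift is suprafacial, so its configuration from 12 passes into the C7–O bond. The step needs regioselective migration of C7 over C4, and the substrate secures it twice: C7 is secondary while C4 is primary, and C4 is further deactivated by the electron-withdrawing β-silyloxy group at C5. Solid NaHCO3 keeps the medium neutral so that the C5 silyloxy group is not eliminated, and the silyl and benzyl ethers offer the peracid neither an alkene nor an electron-rich arene.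

Step 15
Reactants: 20 (4S,5S,6S)-6-[(2S)-1-(benzyloxy)-3-(TBSO)propan-2-yl]-4-(TBSO)-5-(TBSO-methyl)tetrahydro-2H-pyran-2-one
Product: 21 (4S,5S,6S)-6-[(2S)-1-hydroxy-3-(TBSO)propan-2-yl]-4-(TBSO)-5-(TBSO-methyl)tetrahydro-2H-pyran-2-one (C9 alcohol)
Conditions: H2 (1 atm), 10% Pd on carbon, EtOAc, rt
Reagents that add atoms: none
Why: Hydrogenolysis of the benzyl ether frees C9–OH alone, because lactone and silyl ethers are inert in ethyl acetate and no alkene is present yet.

Step 16
Reactants: 21 C9 alcohol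
Product: 22 C9 aldehyde (21 with CH2OH oxidised to CHO; stereocentres as in 21)
Conditions: Dess–Martin periodinane, NaHCO3, CH2Cl2, 0 °C
Reagents that add atoms: none
Why: Dess–Martin oxidation under buffered, base-free conditions avoids epimerisation at C8 and β-elimination of the lactone oxygen at C7, and the aldehyde is used at once.

Step 17
Reactants: 22 C9 aldehyde; 11 (2E,4S,5Z)-2-iodo-4-methylhepta-2,5-diene
Product: 24 (9R)-allylic alcohol (C9–C10 bond formed; 10E and 13Z alkenes; lactone part as in 22), via alkenylchromium dichloride 23 (not isolated)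
Conditions: CrCl2 (5 equiv), NiCl2 (2 mol %), DMSO, rt
Reagents that add atoms: none
Why: Nozaki–Hiyama–Kishi reaction, in which the alkenylchromium reagent adds to the aldehyde only (the lactone is untouched) with retention of the E geometry, and Felkin–Anh attack anti to the branched ring carbon C7 on C8 should favour the 9R carbinol, the 9S epimer being removed by chromatography.

Step 18
Reactants: 24 (9R)-allylic alcohol
Product: 25 (9R,10R,11R)-10,11-epoxy alcohol (epoxide as in the target)
Conditions: VO(acac)2 (5 mol %), t-BuOOH, CH2Cl2, 0 °C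
Reagents that add atoms: tert-butyl hydroperoxide, CC(C)(C)OO
Why: Hydroxyl-directed vanadium-catalysed epoxidation touches only the allylic C10=C11 bond, and A(1,2) strain (H-9 eclipsing the C10 methyl, C8 on the face away from the oxidant) directs oxygen to the face that, for the 9R carbinol, is the 10R,11R epoxide of the target.

Step 19
Reactants: 25 (9R,10R,11R)-10,11-epoxy alcohol
Product: 26 10,11-epoxy C9 ketone (epoxide and all other centres unchanged)
Conditions: Dess–Martin periodinane, NaHCO3, CH2Cl2, 0 °C to rt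
Reagents that add atoms: none
Why: Dess–Martin oxidation of the single free carbinol under buffered conditions, so that neither the epoxide nor the base-sensitive C8 centre is disturbed.

Step 20
Reactants: 26 10,11-epoxy C9 ketone
Product: 27 (9S,10R,11R)-10,11-epoxy alcohol
Conditions: K[HB(sec-Bu)3], THF, −78 °C
Reagents that add atoms: none
Why: Diastereoselective ketone reduction by a bulky non-chelating hydride, for which attack anti to the C7 branch on C8 and anti to the epoxide C–O bond on C10 (Felkin–Anh control from both sides) falls on the same carbonyl face and should give the 9S alcohol, while any 9R alcohol 25 re-formed can be sent back through step 19.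

Step 21
Reactants: 27 (9S,10R,11R)-10,11-epoxy alcohol
Product: 28 C9 triethylsilyl ether of 27
Conditions: Et3SiOTf, 2,6-lutidine, CH2Cl2, −78 °C
Reagents that add atoms: triethylsilyl trifluoromethanesulfonate, CC[Si](CC)(CC)OS(=O)(=O)C(F)(F)F
Why: Silylation with a silyl triflate and a hindered base at low temperature protects the congested C9 carbinol quickly enough to spare the epoxide.

Step 22
Reactants: 28 C9 triethylsilyl ether of 27
Product: 30 C7-hydroxy C3 ethyl ketone (open C1–C15 chain; TBSO on C5, C16, C17; TES ether on C9), via lithium lactolate 29 (not isolated)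
Conditions: EtLi (1.2 equiv), THF, −78 °C; then AcOH, −78 °C
Reagents that add atoms: ethyllithium, [Li]CC
Why: Mono-addition of an alkyllithium to a δ-lactone works because the tetrahedral lithium lactolate is stable at −78 °C and opens only on protonation, releasing the ethyl ketone and the free C7 carbinol together after the nucleophile has been quenched.

Step 23
Reactants: 30 C7-hydroxy C3 ethyl ketone
Product: 31 C3,C7-diketone (per-silylated target)
Conditions: Dess–Martin periodinane, NaHCO3, CH2Cl2, 0 °C to rt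
Reagents that add atoms: none
Why: Dess–Martin oxidation of the only free hydroxyl (any cyclic hemiketal tautomer of 30 reacts through the open form), so that C6 and C8 become enolisable only at this late, buffered stage.

Step 24
Reactants: 31 C3,C7-diketone
Product: 32 (5S,6R,8R,9S,10R,11R,12S,13Z)-10,11-epoxy-5,9-dihydroxy-6,8-bis(hydroxymethyl)-10,12-dimethylpentadec-13-ene-3,7-dione (CNP0266199.1)
Conditions: HF·pyridine, pyridine, THF, 0 °C to rt
Reagents that add atoms: none
Why: Global desilylation with pyridine-buffered HF·pyridine is mild enough for the trisubstituted epoxide and the β-hydroxy ketones, and it touches no stereocentre.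

Compound list
1 | methyl (R)-3-hydroxy-2-methylpropanoate | C[C@H](CO)C(=O)OC | starting material
2 | methyl (R)-3-(tert-butyldimethylsilyloxy)-2-methylpropanoate | C[C@H](CO[Si](C)(C)C(C)(C)C)C(=O)OC | intermediate
3 | (R)-3-(tert-butyldimethylsilyloxy)-2-methylpropanal | C[C@H](CO[Si](C)(C)C(C)(C)C)C=O | intermediate
4 | tert-butyldimethylsilyl ether of (2S,3Z)-2-methylpent-3-en-1-ol | C/C=C\[C@H](C)CO[Si](C)(C)C(C)(C)C | intermediate
5 | (2S,3Z)-2-methylpent-3-en-1-ol | C/C=C\[C@H](C)CO | intermediate
6 | (2S,3Z)-2-methylpent-3-enal | C/C=C\[C@H](C)C=O | intermediate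
7 | (3S,4Z)-1,1-dibromo-3-methylhexa-1,4-diene | C/C=C\[C@H](C)C=C(Br)Br | intermediate
8 | lithium (3S,4Z)-3-methylhex-4-en-1-yn-1-ide (not isolated) | C/C=C\[C@H](C)C#C[Li] | intermediate
9 | (4S,5Z)-4-methylhept-5-en-2-yne | C/C=C\[C@H](C)C#CC | intermediate
10 | chlorobis(cyclopentadienyl)[(2E,4S,5Z)-4-methylhepta-2,5-dien-2-yl]zirconium (not isolated) | C/C=C\[C@H](C)/C=C(\C)[Zr](Cl)(C1C=CC=C1)C1C=CC=C1 | intermediate
11 | (2E,4S,5Z)-2-iodo-4-methylhepta-2,5-diene | C/C=C\[C@H](C)/C=C(\C)I | intermediate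
12 | (3aS,4R,5S,6aR)-5-hydroxy-4-(hydroxymethyl)hexahydro-2H-cyclopenta[b]furan-2-one | O=C1C[C@H]2[C@H](CO)[C@@H](O)C[C@H]2O1 | starting material
13 | (3aS,4R,5S,6aR)-5-(TBSO)-4-(TBSO-methyl)hexahydro-2H-cyclopenta[b]furan-2-one | O=C1C[C@H]2[C@H](CO[Si](C)(C)C(C)(C)C)[C@@H](O[Si](C)(C)C(C)(C)C)C[C@H]2O1 | intermediate
14 | lithium enolate of 13 (not isolated) | [Li]OC1=C[C@H]2[C@H](CO[Si](C)(C)C(C)(C)C)[C@@H](O[Si](C)(C)C(C)(C)C)C[C@H]2O1 | intermediate
15 | (3S,3aR,4R,5S,6aR)-3-[(benzyloxy)methyl]-5-(TBSO)-4-(TBSO-methyl)hexahydro-2H-cyclopenta[b]furan-2-one | O=C1[C@H](COCc2ccccc2)[C@H]3[C@H](CO[Si](C)(C)C(C)(C)C)[C@@H](O[Si](C)(C)C(C)(C)C)C[C@H]3O1 | intermediate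
16 | (1R,2S,3R,4S)-2-[(2R)-1-(benzyloxy)-3-hydroxypropan-2-yl]-4-(TBSO)-3-(TBSO-methyl)cyclopentan-1-ol | OC[C@H](COCc1ccccc1)[C@H]2[C@H](CO[Si](C)(C)C(C)(C)C)[C@@H](O[Si](C)(C)C(C)(C)C)C[C@H]2O | intermediate
17 | (1R,2S,3R,4S)-2-[(2S)-1-(benzyloxy)-3-(TBSO)propan-2-yl]-4-(TBSO)-3-(TBSO-methyl)cyclopentan-1-ol | CC(C)(C)[Si](C)(C)OC[C@H](COCc1ccccc1)[C@H]2[C@H](CO[Si](C)(C)C(C)(C)C)[C@@H](O[Si](C)(C)C(C)(C)C)C[C@H]2O | intermediate
18 | (2S,3R,4S)-2-[(2S)-1-(benzyloxy)-3-(TBSO)propan-2-yl]-4-(TBSO)-3-(TBSO-methyl)cyclopentan-1-one (C3–C9 cyclopentanone) | CC(C)(C)[Si](C)(C)OC[C@H](COCc1ccccc1)[C@H]2[C@H](CO[Si](C)(C)C(C)(C)C)[C@@H](O[Si](C)(C)C(C)(C)C)CC2=O | intermediate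
19 | peroxyester (Criegee-type) adduct of 18 at C3, either configuration at C3 (not isolated) | CC(C)(C)[Si](C)(C)OC[C@H](COCc1ccccc1)[C@H]2[C@H](CO[Si](C)(C)C(C)(C)C)[C@@H](O[Si](C)(C)C(C)(C)C)CC2(O)OOC(=O)c3cccc(Cl)c3 | intermediate
20 | (4S,5S,6S)-6-[(2S)-1-(benzyloxy)-3-(TBSO)propan-2-yl]-4-(TBSO)-5-(TBSO-methyl)tetrahydro-2H-pyran-2-one (C3–C9 δ-lactone) | CC(C)(C)[Si](C)(C)OC[C@H](COCc1ccccc1)[C@@H]2OC(=O)C[C@H](O[Si](C)(C)C(C)(C)C)[C@H]2CO[Si](C)(C)C(C)(C)C | intermediate
21 | (4S,5S,6S)-6-[(2S)-1-hydroxy-3-(TBSO)propan-2-yl]-4-(TBSO)-5-(TBSO-methyl)tetrahydro-2H-pyran-2-one (C9 alcohol) | CC(C)(C)[Si](C)(C)OC[C@H](CO)[C@@H]1OC(=O)C[C@H](O[Si](C)(C)C(C)(C)C)[C@H]1CO[Si](C)(C)C(C)(C)C | intermediate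
22 | C9 aldehyde (21 with C9 as CHO) | CC(C)(C)[Si](C)(C)OC[C@H](C=O)[C@@H]1OC(=O)C[C@H](O[Si](C)(C)C(C)(C)C)[C@H]1CO[Si](C)(C)C(C)(C)C | intermediate
23 | dichloro[(2E,4S,5Z)-4-methylhepta-2,5-dien-2-yl]chromium (not isolated) | C/C=C\[C@H](C)/C=C(\C)[Cr](Cl)Cl | intermediate
24 | (9R)-allylic alcohol (10E,13Z; lactone part as in 22) | C/C=C\[C@H](C)/C=C(\C)[C@H](O)[C@@H](CO[Si](C)(C)C(C)(C)C)[C@@H]1OC(=O)C[C@H](O[Si](C)(C)C(C)(C)C)[C@H]1CO[Si](C)(C)C(C)(C)C | intermediate
25 | (9R,10R,11R)-10,11-epoxy alcohol | C/C=C\[C@H](C)[C@H]1O[C@]1(C)[C@H](O)[C@@H](CO[Si](C)(C)C(C)(C)C)[C@@H]2OC(=O)C[C@H](O[Si](C)(C)C(C)(C)C)[C@H]2CO[Si](C)(C)C(C)(C)C | intermediate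
26 | 10,11-epoxy C9 ketone | C/C=C\[C@H](C)[C@H]1O[C@]1(C)C(=O)[C@@H](CO[Si](C)(C)C(C)(C)C)[C@@H]2OC(=O)C[C@H](O[Si](C)(C)C(C)(C)C)[C@H]2CO[Si](C)(C)C(C)(C)C | intermediate
27 | (9S,10R,11R)-10,11-epoxy alcohol | C/C=C\[C@H](C)[C@H]1O[C@]1(C)[C@@H](O)[C@@H](CO[Si](C)(C)C(C)(C)C)[C@@H]2OC(=O)C[C@H](O[Si](C)(C)C(C)(C)C)[C@H]2CO[Si](C)(C)C(C)(C)C | intermediate
28 | C9 triethylsilyl ether of 27 | C/C=C\[C@H](C)[C@H]1O[C@]1(C)[C@@H](O[Si](CC)(CC)CC)[C@@H](CO[Si](C)(C)C(C)(C)C)[C@@H]2OC(=O)C[C@H](O[Si](C)(C)C(C)(C)C)[C@H]2CO[Si](C)(C)C(C)(C)C | intermediate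
29 | lithium lactolate from 28 and ethyllithium, either configuration at C3 (not isolated) | C/C=C\[C@H](C)[C@H]1O[C@]1(C)[C@@H](O[Si](CC)(CC)CC)[C@@H](CO[Si](C)(C)C(C)(C)C)[C@@H]2OC(CC)(O[Li])C[C@H](O[Si](C)(C)C(C)(C)C)[C@H]2CO[Si](C)(C)C(C)(C)C | intermediate
30 | C7-hydroxy C3 ethyl ketone (TBSO on C5, C16, C17; TES ether on C9) | C/C=C\[C@H](C)[C@H]1O[C@]1(C)[C@@H](O[Si](CC)(CC)CC)[C@@H](CO[Si](C)(C)C(C)(C)C)[C@H](O)[C@H](CO[Si](C)(C)C(C)(C)C)[C@@H](O[Si](C)(C)C(C)(C)C)CC(=O)CC | intermediate
31 | C3,C7-diketone (per-silylated target) | C/C=C\[C@H](C)[C@H]1O[C@]1(C)[C@@H](O[Si](CC)(CC)CC)[C@@H](CO[Si](C)(C)C(C)(C)C)C(=O)[C@H](CO[Si](C)(C)C(C)(C)C)[C@@H](O[Si](C)(C)C(C)(C)C)CC(=O)CC | intermediate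
32 | (5S,6R,8R,9S,10R,11R,12S,13Z)-10,11-epoxy-5,9-dihydroxy-6,8-bis(hydroxymethyl)-10,12-dimethylpentadec-13-ene-3,7-dione | C/C=C\[C@H](C)[C@H]1O[C@]1(C)[C@@H](O)[C@@H](CO)C(=O)[C@H](CO)[C@@H](O)CC(=O)CC | target

Total step count: 24. Longest linear sequence: 16 steps (steps 9–24 from 12; steps 1–8 followed by 17–24 from 1 are equally long).

Steps most likely to fail

Step 20. Hydride delivery to the hindered epoxy ketone may discriminate the two carbonyl faces poorly, or chelation through the epoxide oxygen may reverse the sense. Setting out from 25, C9 is inverted by substitution instead of by reduction: a Mitsunobu reaction with chloroacetic acid (PPh3, diisopropyl azodicarboxylate, toluene, 0 °C to rt) should give the C9-inverted chloroacetate F1. Thiourea and NaHCO3 in ethanol at rt then remove the chloroacetyl group without touching the lactone, and the route is rejoined at 27.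

Step 17. The chromium-mediated addition may show poor facial selectivity at C9, so that material is lost as the unwanted epimer. Setting out from 22 and 11, the coupling is run without regard to selectivity to give 24 together with its 9S epimer F2. Dess–Martin oxidation of the mixture (NaHCO3, CH2Cl2) converges both on the enone F3. Corey–Bakshi–Shibata reduction (the antipode of 2-methyl-CBS-oxazaborolidine that gives the 9R carbinol, catecholborane, toluene, −78 °C, the alkenyl arm acting as the larger ketone substituent) then sets C9 under reagent control, and the route is rejoined at 24.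

Step 22. Over-addition to the released ketone, or enolisation of the lactone with β-elimination of the C5 silyloxy group, may compete with clean mono-addition. Setting out from 28, the lactone is first opened with MeNH(OMe)·HCl and i-PrMgCl (THF, −20 °C) to the δ-hydroxy N-methoxy-N-methylamide F4. Its chelated tetrahedral adduct with EtMgBr (3 equiv, THF, 0 °C) cannot add a second time, and work-up rejoins the route at 30.

Further compounds
F1 | step 20 | C9-inverted (9S) chloroacetate of the 10,11-epoxy alcohol | C/C=C\[C@H](C)[C@H]1O[C@]1(C)[C@@H](OC(=O)CCl)[C@@H](CO[Si](C)(C)C(C)(C)C)[C@@H]2OC(=O)C[C@H](O[Si](C)(C)C(C)(C)C)[C@H]2CO[Si](C)(C)C(C)(C)C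
F2 | step 17 | 9S epimer of allylic alcohol 24 | C/C=C\[C@H](C)/C=C(\C)[C@@H](O)[C@@H](CO[Si](C)(C)C(C)(C)C)[C@@H]1OC(=O)C[C@H](O[Si](C)(C)C(C)(C)C)[C@H]1CO[Si](C)(C)C(C)(C)C
F3 | step 17 | C9 enone (10E,13Z) | C/C=C\[C@H](C)/C=C(\C)C(=O)[C@@H](CO[Si](C)(C)C(C)(C)C)[C@@H]1OC(=O)C[C@H](O[Si](C)(C)C(C)(C)C)[C@H]1CO[Si](C)(C)C(C)(C)C
F4 | step 22 | C7-hydroxy C3 N-methoxy-N-methylamide | C/C=C\[C@H](C)[C@H]1O[C@]1(C)[C@@H](O[Si](CC)(CC)CC)[C@@H](CO[Si](C)(C)C(C)(C)C)[C@H](O)[C@H](CO[Si](C)(C)C(C)(C)C)[C@@H](O[Si](C)(C)C(C)(C)C)CC(=O)N(C)OC
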